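Retrosynthesis: the 3'-O-benzyl group comes off last. Ring C is cut at O1–C2 and C2–C3 (C2 is a one-carbon unit from DMF), which leaves a benzyl 2,4,6-trihydroxyphenyl ketone.
Enabling feature: in ring A the oxygens on C5, C7 and C8a alternate with C6–H, C8–H and C4a, and C4a carries the acyl carbon C4. This ring is the enol form of a 2-acylcyclohexane-1,3,5-trione, so it can be opened at C4a–C5 (equivalent to C4a–C8a) to a linear 3,5,7-trioxo ester with C3 and ring B at its far end.
The chain is cut once more at C4a–C4, into the trianion of methyl 3,5-dioxohexanoate (from dehydroacetic acid) and the ring B arylacetic N-methoxy-N-methylamide.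
Ring B is bought as 2,4,6-trimethoxybenzaldehyde. Its CHO is exchanged for the 3'-oxygen, which is capped as the benzyl ether; a new CHO is then introduced and homologated by one carbon.
Forward order: ring B fragment, chain joined, ring A by Claisen folding, ring C by formylative closure, debenzylation. Building ring A avoids a Friedel–Crafts acylation in which the equally electron-rich ring B would compete with phloroglucinol.
Stereochemistry: the target has no stereocentre and no configurable double bond, so nothing has to be controlled.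
Key step: step 10

Remark: β-polycarbonyl compounds are drawn as keto tautomers although they are largely enolised. The enol ether of step 4 is taken as an E/Z mixture, because both isomers hydrolyse to the same aldehyde.

Step 1
Reactants: 1 2,4,6-trimethoxybenzaldehyde
Product: 3 2,4,6-trimethoxyphenol, via 2,4,6-trimethoxyphenyl formate 2 (not isolated)
Conditions: 30% aq. H2O2 (slight excess), H2SO4 (cat.), MeOH, rt, under N2
Reagents that add atoms: hydrogen peroxide, OO
Why: Acid-catalysed Dakin-type (Baeyer–Villiger) oxidation, in which hydrogen peroxide adds to the activated aldehyde, the very electron-rich aryl group migrates to oxygen, and formate 2 is methanolysed in the same flask.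

Step 2
Reactants: 3 2,4,6-trimethoxyphenol; 4 benzyl bromide
Product: 5 2-(benzyloxy)-1,3,5-trimethoxybenzene
Conditions: K2CO3, DMF, 50 °C
Reagents that add atoms: benzyl bromide (compound 4), BrCc1ccccc1
Why: Williamson ether synthesis (SN2 of the phenoxide on 4); the benzyl ether should survive the acid, strong base and Mg(OMe)2 used later and can be removed at the end by hydrogenolysis.

Step 3
Reactants: 5 2-(benzyloxy)-1,3,5-trimethoxybenzene
Product: 7 3-(benzyloxy)-2,4,6-trimethoxybenzaldehyde, via aryl iminium chloride 6 (not isolated)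
Conditions: POCl3, DMF, 0 °C to rt; then ice–water
Reagents that add atoms: N,N-dimethylformamide, CN(C)C=O; water, O
Why: Vilsmeier–Haack formylation; the two free positions of 5 are equivalent by symmetry, each is ortho or para to three methoxy groups, and the new formyl group suppresses a second substitution.

Step 4
Reactants: 7 3-(benzyloxy)-2,4,6-trimethoxybenzaldehyde
Product: 8 2-(benzyloxy)-1,3,5-trimethoxy-4-(2-methoxyethenyl)benzene (E/Z mixture)
Conditions: MeOCH2PPh3Cl, KOtBu, THF, 0 °C to rt
Reagents that add atoms: (methoxymethyl)triphenylphosphonium chloride, COC[P+](c1ccccc1)(c1ccccc1)c1ccccc1.[Cl-]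
Why: Wittig olefination with the non-stabilised methoxymethylene ylide, which is reactive enough for an electron-rich, di-ortho-substituted benzaldehyde; the alkene geometry is irrelevant.

Step 5
Reactants: 8 2-(benzyloxy)-1,3,5-trimethoxy-4-(2-methoxyethenyl)benzene
Product: 9 2-[3-(benzyloxy)-2,4,6-trimethoxyphenyl]acetaldehyde
Conditions: 2 M aq. HCl (cat.), THF, 40 °C; crude aldehyde used at once
Reagents that add atoms: water, O
Why: Acid-catalysed enol ether hydrolysis, in which protonation at the benzylic carbon gives the oxocarbenium ion, water adds and methanol leaves, while aryl methyl and benzyl ethers are inert to dilute acid.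

Step 6
Reactants: 9 2-[3-(benzyloxy)-2,4,6-trimethoxyphenyl]acetaldehyde
Product: 10 2-[3-(benzyloxy)-2,4,6-trimethoxyphenyl]acetic acid
Conditions: NaClO2, NaH2PO4, 2-methyl-2-butene (large excess), t-BuOH–THF–H2O, 0 °C to rt
Reagents that add atoms: sodium chlorite, [Na+].[O-]Cl=O
Why: Pinnick oxidation, in which chlorous acid adds to the aldehyde and fragments to the acid, and the excess alkene intercepts HOCl before it can chlorinate the free C5 position of ring B.

Step 7
Reactants: 10 2-[3-(benzyloxy)-2,4,6-trimethoxyphenyl]acetic acid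
Product: 12 2-[3-(benzyloxy)-2,4,6-trimethoxyphenyl]-N-methoxy-N-methylacetamide, via acyl imidazole 11 (not isolated)
Conditions: 1,1'-carbonyldiimidazole, CH2Cl2, rt; then MeNHOMe·HCl, rt
Reagents that add atoms: N,O-dimethylhydroxylamine hydrochloride, CNOC.Cl
Why: Weinreb amide formation by carbonyldiimidazole activation; the imidazole released in the activation frees the amine from its salt, and the near-neutral medium leaves all ethers untouched.

Step 8
Reactants: 13 dehydroacetic acid
Product: 15 methyl 3,5-dioxohexanoate, via methyl 2-acetyl-3,5-dioxohexanoate 14 (not isolated)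
Conditions: Mg(OMe)2, MeOH, reflux; then cold aq. HCl; distillation
Reagents that add atoms: methanol, CO
Why: Alkoxide lactone opening followed by retro-Claisen deacetylation; methoxide opens 13 to the triacylmethane 14, which loses its acetyl group, while magnesium chelation shields the remaining 3,5-dioxo ester from further cleavage.

Step 9
Reactants: 15 methyl 3,5-dioxohexanoate; 12 2-[3-(benzyloxy)-2,4,6-trimethoxyphenyl]-N-methoxy-N-methylacetamide
Product: 18 methyl 8-[3-(benzyloxy)-2,4,6-trimethoxyphenyl]-3,5,7-trioxooctanoate, via trilithium trianion 16 (not isolated), via trilithium tetrahedral adduct 17 (not isolated)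
Conditions: LiN(iPr)2 (3.0 equiv per 15), THF, −78 to 0 °C; 12 (0.6 equiv per 15), −78 to 0 °C; cold aq. HCl; crude 18 carried on at once
Reagents that add atoms: none
Why: Polyanion acylation with a Weinreb amide; the last-formed, least stabilised terminal carbanion of 16 is its most nucleophilic site, and the chelated adduct 17 withholds the new ketone until the acidic quench, so neither over-addition nor proton exchange with the product should interfere.

Step 10
Reactants: 18 methyl 8-[3-(benzyloxy)-2,4,6-trimethoxyphenyl]-3,5,7-trioxooctanoate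
Product: 20 2-[3-(benzyloxy)-2,4,6-trimethoxyphenyl]-1-(2,4,6-trihydroxyphenyl)ethanone, via cyclohexanetrione tautomer 19 (not isolated)
Conditions: 18 added to Mg(OMe)2 (4 equiv) in MeOH, rt, then reflux; cold aq. HCl
Reagents that add atoms: none
Why: Mg(OMe)2 ionises the two methylenes that lie between ketones (C4 and C6), so the C3, C5 and C7 carbonyls are all bound to divalent magnesium as enolates; the cis-chelate geometry curls the chain, C6 adds to the ester carbon C1, methoxide is expelled, and trione 19 enolises to the phloroglucinol, which stays a magnesium phenoxide chelate until the acid work-up. The closest known reaction type is the base-mediated intramolecular Claisen (Dieckmann-type) condensation of 3,5,7-triketo esters, and of the 6-(2-oxoalkyl)-4-hydroxy-2-pyrones that open to them, to acylphloroglucinols. Ring A closes in the 6-exo-trig mode at the ester carbonyl, and the new C6–C1 bond is the C4a–C5 bond of the target (or C4a–C8a, the two being equivalent until ring C is closed). No stereocentre is formed. The selectivity needed is Claisen folding over aldol folding (C2 onto C7), over lactonisation and over reaction at C8. It is secured because the ester is the only carbonyl left as an electrophile in the fully enolised chelate (hence 18 is added to the base, never the reverse), because O-acylation is reversible in methoxide whereas aromatisation is not, and because C8–H is only singly activated and screened by the two ortho methoxy groups of ring B.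

Step 11
Reactants: 20 2-[3-(benzyloxy)-2,4,6-trimethoxyphenyl]-1-(2,4,6-trihydroxyphenyl)ethanone
Product: 22 3-[3-(benzyloxy)-2,4,6-trimethoxyphenyl]-5,7-dihydroxy-4H-chromen-4-one, via enaminoketone 21 (not isolated)
Conditions: BF3·OEt2, DMF, rt to 50 °C; MsCl in DMF, 50 to 80 °C; then ice–water
Reagents that add atoms: N,N-dimethylformamide, CN(C)C=O
Why: Vilsmeier-type formylation and cyclisation of a 2-hydroxydeoxybenzoin; BF3 coordination to the ortho-hydroxy ketone promotes enolisation towards the methylene, the enol attacks the iminium reagent made from DMF and MsCl to give 21, and addition of either ortho hydroxyl (equivalent by symmetry) with loss of dimethylamine closes ring C.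

Step 12
Reactants: 22 3-[3-(benzyloxy)-2,4,6-trimethoxyphenyl]-5,7-dihydroxy-4H-chromen-4-one
Product: 23 5,7-dihydroxy-3-(3-hydroxy-2,4,6-trimethoxyphenyl)-4H-chromen-4-one (target)
Conditions: H2 (1 atm), 10% Pd/C, EtOAc–MeOH, rt, stopped after one equivalent of H2
Reagents that add atoms: none
Why: Catalytic hydrogenolysis of the aryl benzyl ether; the C2–C3 double bond is part of the 4-pyrone and is shielded by the di-ortho-substituted ring B, so it should be reduced much more slowly.

Compound list
1 | 2,4,6-trimethoxybenzaldehyde | COc1cc(OC)c(C=O)c(OC)c1 | starting material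
2 | 2,4,6-trimethoxyphenyl formate | COc1cc(OC)c(OC=O)c(OC)c1 | intermediate
3 | 2,4,6-trimethoxyphenol | COc1cc(OC)c(O)c(OC)c1 | intermediate
4 | benzyl bromide | BrCc1ccccc1 | starting material
5 | 2-(benzyloxy)-1,3,5-trimethoxybenzene | COc1cc(OC)c(OCc2ccccc2)c(OC)c1 | intermediate
6 | N-[3-(benzyloxy)-2,4,6-trimethoxybenzylidene]-N-methylmethanaminium chloride | C[N+](C)=Cc1c(OC)cc(OC)c(OCc2ccccc2)c1OC.[Cl-] | intermediate
7 | 3-(benzyloxy)-2,4,6-trimethoxybenzaldehyde | O=Cc1c(OC)cc(OC)c(OCc2ccccc2)c1OC | intermediate
8 | 2-(benzyloxy)-1,3,5-trimethoxy-4-(2-methoxyethenyl)benzene (E/Z mixture) | COC=Cc1c(OC)cc(OC)c(OCc2ccccc2)c1OC | intermediate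
9 | 2-[3-(benzyloxy)-2,4,6-trimethoxyphenyl]acetaldehyde | O=CCc1c(OC)cc(OC)c(OCc2ccccc2)c1OC | intermediate
10 | 2-[3-(benzyloxy)-2,4,6-trimethoxyphenyl]acetic acid | OC(=O)Cc1c(OC)cc(OC)c(OCc2ccccc2)c1OC | intermediate
11 | 2-[3-(benzyloxy)-2,4,6-trimethoxyphenyl]-1-(1H-imidazol-1-yl)ethanone | O=C(Cc1c(OC)cc(OC)c(OCc2ccccc2)c1OC)n1ccnc1 | intermediate
12 | 2-[3-(benzyloxy)-2,4,6-trimethoxyphenyl]-N-methoxy-N-methylacetamide | CON(C)C(=O)Cc1c(OC)cc(OC)c(OCc2ccccc2)c1OC | intermediate
13 | dehydroacetic acid (3-acetyl-6-methylpyran-2,4-dione) | CC1=CC(=O)C(C(C)=O)C(=O)O1 | starting material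
14 | methyl 2-acetyl-3,5-dioxohexanoate | COC(=O)C(C(C)=O)C(=O)CC(C)=O | intermediate
15 | methyl 3,5-dioxohexanoate | COC(=O)CC(=O)CC(C)=O | intermediate
16 | trilithium trianion of methyl 3,5-dioxohexanoate | [Li+].[Li+].[Li+].COC([O-])=CC([O-])=CC([O-])=C | intermediate
17 | trilithium tetrahedral adduct of 16 and 12 (transient carbinolamine carbon, configuration irrelevant) | [Li+].[Li+].[Li+].COC([O-])=CC([O-])=CC(=O)CC([O-])(Cc1c(OC)cc(OC)c(OCc2ccccc2)c1OC)N(C)OC | intermediate
18 | methyl 8-[3-(benzyloxy)-2,4,6-trimethoxyphenyl]-3,5,7-trioxooctanoate | COC(=O)CC(=O)CC(=O)CC(=O)Cc1c(OC)cc(OC)c(OCc2ccccc2)c1OC | intermediate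
19 | 2-{[3-(benzyloxy)-2,4,6-trimethoxyphenyl]acetyl}cyclohexane-1,3,5-trione | O=C(Cc1c(OC)cc(OC)c(OCc2ccccc2)c1OC)C1C(=O)CC(=O)CC1=O | intermediate
20 | 2-[3-(benzyloxy)-2,4,6-trimethoxyphenyl]-1-(2,4,6-trihydroxyphenyl)ethanone | O=C(Cc1c(OC)cc(OC)c(OCc2ccccc2)c1OC)c1c(O)cc(O)cc1O | intermediate
21 | 2-[3-(benzyloxy)-2,4,6-trimethoxyphenyl]-3-(dimethylamino)-1-(2,4,6-trihydroxyphenyl)prop-2-en-1-one | CN(C)C=C(C(=O)c1c(O)cc(O)cc1O)c1c(OC)cc(OC)c(OCc2ccccc2)c1OC | intermediate
22 | 3-[3-(benzyloxy)-2,4,6-trimethoxyphenyl]-5,7-dihydroxy-4H-chromen-4-one | COc1cc(OC)c(-c2coc3cc(O)cc(O)c3c2=O)c(OC)c1OCc1ccccc1 | intermediate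
23 | 5,7-dihydroxy-3-(3-hydroxy-2,4,6-trimethoxyphenyl)-4H-chromen-4-one | COc1cc(OC)c(-c2coc3cc(O)cc(O)c3c2=O)c(OC)c1O | target

Total step count: 12. Longest linear sequence: 11 (steps 1–7, then 9–12); step 8 is the one-step side branch.

Steps most likely to fail

Step 9. The third deprotonation of 15 may be incomplete. The α-methylene of 12 may transfer a proton to the terminal carbanion instead of being acylated. The free polyketone may also cyclise prematurely during quench and isolation. The fallback sets out from 13 and 12 and comes back at 18, and it carries the chain as a lactone instead of an open ester. Hot 90% H2SO4 deacetylates 13 to 4-hydroxy-6-methyl-2H-pyran-2-one F1. Two equivalents of LiN(iPr)2 in THF convert F1 into the dilithium dianion of 4-hydroxy-6-methyl-2H-pyran-2-one F2, which is a less basic nucleophile than a trianion. Acylation of F2 at its exocyclic carbon by 12 should give 6-{3-[3-(benzyloxy)-2,4,6-trimethoxyphenyl]-2-oxopropyl}-4-hydroxy-2H-pyran-2-one F3, a storable solid form of the chain. Mg(OMe)2 in MeOH then opens the lactone by methanolysis and releases 18 as its magnesium chelate directly in the medium of step 10, where it folds without isolation.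

Step 10. The chain may fold in the aldol sense (C2 onto C7), it may lactonise through the C5 enolate oxygen without reverting, or methoxide may cleave it by retro-Claisen reaction. The fallback sets out from 7 and comes back at 20, and in it ring A is bought rather than built. van Leusen reductive cyanation of 7 (TosMIC, KOtBu, DME, −50 °C; then MeOH, reflux) should give [3-(benzyloxy)-2,4,6-trimethoxyphenyl]acetonitrile F4. Hoesch acylation of purchased phloroglucinol with F4 (ZnCl2, HCl gas, Et2O, 0 °C) should precipitate 2-[3-(benzyloxy)-2,4,6-trimethoxyphenyl]-1-(2,4,6-trihydroxyphenyl)ethaniminium chloride F5. Hot water hydrolyses F5 to 20. Phloroglucinol is used in excess because ring B is itself a competent nucleophile.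

Step 11. C-formylation may be slow at a methylene wedged between the carbonyl group and a di-ortho-substituted ring. Electrophilic attack on ring A and Lewis-acid-induced loss of the benzyl ether may compete. The fallback sets out from 20 (with 4) and comes back at 23. It caps ring A so that a basic aminomethylenating reagent can be used hot and without any Lewis acid. Two equivalents of 4 with K2CO3 in DMF leave only the chelated hydroxyl free and should give 1-[2,4-bis(benzyloxy)-6-hydroxyphenyl]-2-[3-(benzyloxy)-2,4,6-trimethoxyphenyl]ethanone F6. Bredereck's reagent (tert-butoxybis(dimethylamino)methane) in toluene at 100 °C should give 1-[2,4-bis(benzyloxy)-6-hydroxyphenyl]-2-[3-(benzyloxy)-2,4,6-trimethoxyphenyl]-3-(dimethylamino)prop-2-en-1-one F7. Warm acetic acid closes F7 to 5,7-bis(benzyloxy)-3-[3-(benzyloxy)-2,4,6-trimethoxyphenyl]-4H-chromen-4-one F8. Hydrogenolysis of all three benzyl ethers (H2, 10% Pd/C) delivers 23.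

Further compounds
F1 | step 9 | 4-hydroxy-6-methyl-2H-pyran-2-one | CC1=CC(O)=CC(=O)O1
F2 | step 9 | dilithium dianion of 4-hydroxy-6-methyl-2H-pyran-2-one | [Li+].[Li+].[CH2-]C1=CC([O-])=CC(=O)O1
F3 | step 9 | 6-{3-[3-(benzyloxy)-2,4,6-trimethoxyphenyl]-2-oxopropyl}-4-hydroxy-2H-pyran-2-one | O=C(CC1=CC(O)=CC(=O)O1)Cc1c(OC)cc(OC)c(OCc2ccccc2)c1OC
F4 | step 10 | [3-(benzyloxy)-2,4,6-trimethoxyphenyl]acetonitrile | N#CCc1c(OC)cc(OC)c(OCc2ccccc2)c1OC
F5 | step 10 | 2-[3-(benzyloxy)-2,4,6-trimethoxyphenyl]-1-(2,4,6-trihydroxyphenyl)ethaniminium chloride | [NH2+]=C(Cc1c(OC)cc(OC)c(OCc2ccccc2)c1OC)c1c(O)cc(O)cc1O.[Cl-]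
F6 | step 11 | 1-[2,4-bis(benzyloxy)-6-hydroxyphenyl]-2-[3-(benzyloxy)-2,4,6-trimethoxyphenyl]ethanone | O=C(Cc1c(OC)cc(OC)c(OCc2ccccc2)c1OC)c1c(O)cc(OCc2ccccc2)cc1OCc1ccccc1
F7 | step 11 | 1-[2,4-bis(benzyloxy)-6-hydroxyphenyl]-2-[3-(benzyloxy)-2,4,6-trimethoxyphenyl]-3-(dimethylamino)prop-2-en-1-one | CN(C)C=C(C(=O)c1c(O)cc(OCc2ccccc2)cc1OCc1ccccc1)c1c(OC)cc(OC)c(OCc2ccccc2)c1OC
F8 | step 11 | 5,7-bis(benzyloxy)-3-[3-(benzyloxy)-2,4,6-trimethoxyphenyl]-4H-chromen-4-one | COc1cc(OC)c(-c2coc3cc(OCc4ccccc4)cc(OCc4ccccc4)c3c2=O)c(OC)c1OCc1ccccc1
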